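**Retrosynthetic overview**
- Target ⇒ aryl acetate cleavage, α-face epoxidation of C8=C9 and acylation of O6 ⇒ dauc-8-ene-4β,6β-diol.
- Diol ⇒ substrate-controlled hydride reduction ⇒ trans-fused 4β-hydroxydauc-8-en-6-one.
- Hydroazulenone ⇒ C1–C10 bond (quaternary centre, closes the seven-membered ring) by electrogenerated cobalt-hydride HAT and 7-endo radical conjugate cyclisation ⇒ cyclopentenyl 2-methylidenebut-3-enyl ketone.
- Dienone ⇒ allylic oxidation and Barbier isoprenylation ⇒ 5-hydroxy-5-isopropyl-2-methylcyclopentenecarbaldehyde.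
- Enal ⇒ ozonolysis/aldol ring contraction of (S)-(+)-terpinen-4-ol, which supplies C4. Ring order: five-membered ring first, seven-membered ring second, oxirane last.

Assumptions: (S)-(+)-terpinen-4-ol is bought in an enantiopure grade (its ee is carried unchanged into the target); 2-(bromomethyl)buta-1,3-diene is taken as a catalogue reagent.

Convention: daucane numbering. C1 = ring-fusion carbon with the angular methyl, C2, C3, C4 = carbinol carbon with isopropyl, C5 = ring-fusion CH, C6 = acyloxy carbon, C7, C8 = methyl-bearing carbon, C9, C10. β = face of the C1 methyl. Target: 1β-Me, 4β-OH, 5α-H, 6β-O-aroyl, 8α,9α-epoxide, i.e. (1R,4R,5S,6R,8R,9S).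

**Step 1**
Reactants: 1 (S)-(+)-terpinen-4-ol
Product: 4 (5R)-5-hydroxy-2-methyl-5-(propan-2-yl)cyclopent-1-ene-1-carbaldehyde, via ozonide 2 (not isolated), via keto aldehyde 3 (not isolated)
Conditions: O3, CH2Cl2, −78 °C; Me2S, −78 °C to rt; concentrate; piperidine (0.2 equiv), AcOH (0.2 equiv), toluene, 60 °C
Reagents that add atoms: ozone, [O-][O+]=O
Why: Criegee ozonolysis followed by amine/acid-catalysed intramolecular aldol condensation (the aldehyde enamine attacks the methyl ketone, 5-exo, as in the limonene-to-cyclopentenecarbaldehyde ring contraction); the carbinol stereocentre is not touched and becomes C4.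

**Step 2**
Reactants: 4 (5R)-5-hydroxy-2-methyl-5-(propan-2-yl)cyclopent-1-ene-1-carbaldehyde; 5 2-(bromomethyl)buta-1,3-diene
Product: 6 1-[(5R)-5-hydroxy-2-methyl-5-(propan-2-yl)cyclopent-1-en-1-yl]-3-methylidenepent-4-en-1-ol (both carbinol epimers)
Conditions: indium powder (1.5 equiv), 5 (1.5 equiv), THF/H2O 1:1, rt
Reagents that add atoms: 2-(bromomethyl)buta-1,3-diene (5), C=CC(=C)CBr
Why: Barbier-type indium-mediated allylation (isoprenylation) adds 1,2 to the hindered enal and tolerates the free tertiary alcohol; the new carbinol centre need not be controlled because step 3 removes it.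

**Step 3**
Reactants: 6 1-[(5R)-5-hydroxy-2-methyl-5-(propan-2-yl)cyclopent-1-en-1-yl]-3-methylidenepent-4-en-1-ol
Product: 7 1-[(5R)-5-hydroxy-2-methyl-5-(propan-2-yl)cyclopent-1-en-1-yl]-3-methylidenepent-4-en-1-one
Conditions: activated MnO2 (15 equiv), CH2Cl2, rt
Reagents that add atoms: none
Why: MnO2 allylic oxidation takes only the secondary allylic alcohol under neutral conditions, which keeps the skipped diene out of conjugation and leaves the tertiary alcohol alone.

**Step 4**
Reactants: 7 1-[(5R)-5-hydroxy-2-methyl-5-(propan-2-yl)cyclopent-1-en-1-yl]-3-methylidenepent-4-en-1-one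
Product: 8 (3R,3aR,8aR)-3-hydroxy-6,8a-dimethyl-3-(propan-2-yl)-1,2,3,3a,8,8a-hexahydroazulen-4(5H)-one (trans-fused; (1R,4R,5R)-4β-hydroxydauc-8-en-6-one)
Conditions: CoBr2 (10 mol %), 4,4′-dimethoxy-2,2′-bipyridine (12 mol %), 2,4,6-trimethylpyridinium tetrafluoroborate (2.5 equiv), n-Bu4NBF4 (0.1 M), MeCN, undivided cell, zinc anode, carbon-felt cathode, constant current 5 mA, 2.2 F/mol, rt
Reagents that add atoms: none
Why: Proposed new method: the cathode reduces the cobalt bipyridine complex to monovalent cobalt, which the pyridinium acid turns into a trivalent cobalt hydride that transfers a hydrogen atom to the exocyclic CH2 of the 2-substituted diene (more substituted allyl radical, formed from the s-trans diene so that C7 and C10 are cis), the primary terminus C10 of this allyl radical adds 7-endo to the electron-poor β-carbon C1 of the enone (6-exo attack at the fully substituted α-carbon C5 is electronically and sterically disfavoured) and the α-keto radical is reduced to the enolate and protonated; the O4–H···O6 hydrogen bond, tightened by zinc ions from the anode, holds the carbonyl oxygen on the β side next to the hydroxyl and away from isopropyl, so the tether lies under the ring and C10 bonds to the α face of C1 (methyl β, cis to OH), and C5 is protonated or equilibrated to the epimer with C6 trans to isopropyl (H5 α, trans fusion); the closest known reaction types are cobalt-electrocatalytic HAT functionalisation of alkenes and MHAT-initiated Giese (reductive olefin coupling) cyclisation.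

**Step 5**
Reactants: 8 (3R,3aR,8aR)-3-hydroxy-6,8a-dimethyl-3-(propan-2-yl)-1,2,3,3a,8,8a-hexahydroazulen-4(5H)-one
Product: 9 (3R,3aS,4R,8aR)-6,8a-dimethyl-3-(propan-2-yl)-1,2,3,3a,4,5,8,8a-octahydroazulene-3,4-diol ((1R,4R,5S,6R)-dauc-8-ene-4β,6β-diol)
Conditions: NaBH4 (1.5 equiv), MeOH, −40 °C
Reagents that add atoms: none
Why: Substrate-controlled borohydride reduction of the hydrogen-bonded β-hydroxy ketone, with hydride entering from the α face anti to the axial angular methyl (as in 4-oxo and 6-oxo 5α-steroids), gives the 6β (6R) alcohol, the syn-1,3-diol.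

**Step 6**
Reactants: 9 (1R,4R,5S,6R)-dauc-8-ene-4β,6β-diol; 10 4-acetoxybenzoyl chloride
Product: 11 (1R,4R,5S,6R)-4β-hydroxydauc-8-en-6β-yl 4-acetoxybenzoate
Conditions: 10 (1.5 equiv), Et3N (2 equiv), DMAP (0.3 equiv), CH2Cl2, 0 °C to 40 °C
Reagents that add atoms: 4-acetoxybenzoyl chloride (10), CC(=O)Oc1ccc(cc1)C(Cl)=O
Why: DMAP-catalysed acylation (nucleophilic catalysis) esterifies the secondary 6-OH while the tertiary 4-OH does not react; no stereocentre changes.

**Step 7**
Reactants: 11 (1R,4R,5S,6R)-4β-hydroxydauc-8-en-6β-yl 4-acetoxybenzoate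
Product: 12 (1R,4R,5S,6R,8R,9S)-8α,9α-epoxy-4β-hydroxydaucan-6β-yl 4-acetoxybenzoate
Conditions: dimethyldioxirane (1.2 equiv, acetone solution), CH2Cl2, −20 °C to 0 °C
Reagents that add atoms: dimethyldioxirane, CC1(C)OO1
Why: Neutral electrophilic epoxidation of the only alkene from the α face, because the axial C1 methyl and the axial 6β-aroyloxy group both screen the β face; this sets C8 and C9, and the absence of acid avoids transannular opening by the 4-OH.

**Step 8**
Reactants: 12 (1R,4R,5S,6R,8R,9S)-8α,9α-epoxy-4β-hydroxydaucan-6β-yl 4-acetoxybenzoate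
Product: 13 (1R,4R,5S,6R,8R,9S)-8α,9α-epoxy-4β-hydroxydaucan-6β-yl 4-hydroxybenzoate (CNP0163817.3)
Conditions: K2CO3 (0.2 equiv), MeOH, 0 °C, 30 min
Reagents that add atoms: none
Why: Base-catalysed transesterification (Zemplén-type methanolysis) cleaves the aryl acetate far faster than the hindered alkyl benzoate, which the phenoxide deactivates, and leaves the epoxide intact.

**Compound list**
1 | (S)-(+)-terpinen-4-ol, (1S)-4-methyl-1-(propan-2-yl)cyclohex-3-en-1-ol | CC1=CC[C@](O)(C(C)C)CC1 | starting material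
2 | secondary ozonide of 1, (3S)-6-methyl-3-(propan-2-yl)-7,8,9-trioxabicyclo[4.2.1]nonan-3-ol (bridgehead epimers) | CC12CC[C@@](O)(C(C)C)CC(OO1)O2 | intermediate (not isolated)
3 | (3S)-3-hydroxy-6-oxo-3-(propan-2-yl)heptanal | O=CC[C@](O)(C(C)C)CCC(C)=O | intermediate (not isolated)
4 | (5R)-5-hydroxy-2-methyl-5-(propan-2-yl)cyclopent-1-ene-1-carbaldehyde | CC1=C(C=O)[C@](O)(C(C)C)CC1 | intermediate
5 | 2-(bromomethyl)buta-1,3-diene | C=CC(=C)CBr | starting material
6 | 1-[(5R)-5-hydroxy-2-methyl-5-(propan-2-yl)cyclopent-1-en-1-yl]-3-methylidenepent-4-en-1-ol (carbinol epimers) | CC1=C(C(O)CC(=C)C=C)[C@](O)(C(C)C)CC1 | intermediate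
7 | 1-[(5R)-5-hydroxy-2-methyl-5-(propan-2-yl)cyclopent-1-en-1-yl]-3-methylidenepent-4-en-1-one | CC1=C(C(=O)CC(=C)C=C)[C@](O)(C(C)C)CC1 | intermediate
8 | (3R,3aR,8aR)-3-hydroxy-6,8a-dimethyl-3-(propan-2-yl)-1,2,3,3a,8,8a-hexahydroazulen-4(5H)-one | CC(C)[C@]1(O)CC[C@]2(C)CC=C(C)CC(=O)[C@H]21 | intermediate
9 | (3R,3aS,4R,8aR)-6,8a-dimethyl-3-(propan-2-yl)-1,2,3,3a,4,5,8,8a-octahydroazulene-3,4-diol | CC(C)[C@]1(O)CC[C@]2(C)CC=C(C)C[C@@H](O)[C@H]21 | intermediate
10 | 4-acetoxybenzoyl chloride | CC(=O)Oc1ccc(cc1)C(Cl)=O | starting material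
11 | (1R,4R,5S,6R)-4β-hydroxydauc-8-en-6β-yl 4-acetoxybenzoate | CC(C)[C@]1(O)CC[C@]2(C)CC=C(C)C[C@@H](OC(=O)c3ccc(OC(C)=O)cc3)[C@H]21 | intermediate
12 | (1R,4R,5S,6R,8R,9S)-8α,9α-epoxy-4β-hydroxydaucan-6β-yl 4-acetoxybenzoate | CC(C)[C@]1(O)CC[C@]2(C)C[C@@H]3O[C@]3(C)C[C@@H](OC(=O)c3ccc(OC(C)=O)cc3)[C@H]21 | intermediate
13 | (1R,4R,5S,6R,8R,9S)-8α,9α-epoxy-4β-hydroxydaucan-6β-yl 4-hydroxybenzoate | CC(C)[C@]1(O)CC[C@]2(C)C[C@@H]3O[C@]3(C)C[C@@H](OC(=O)c3ccc(O)cc3)[C@H]21 | target

**Totals**
Total step count: 8. Longest linear sequence: 8 steps (1 to 13).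

**Steps most likely to fail, with fallbacks**

Step 4 (the new electrochemical cyclisation). The allyl radical may be reduced before it cyclises (diene hydrogenation), hydrogen may be delivered to the wrong diene terminus, or the C1 face selectivity may be low. The fallback uses known chemistry, sets out from 4 and comes back at 8. Allylmagnesium bromide (2.2 equiv, THF, −78 °C) adds to 4 to give the allyl carbinol (1S)-1-[(5R)-5-hydroxy-2-methyl-5-(propan-2-yl)cyclopent-1-en-1-yl]but-3-en-1-ol F5 (the 6S epimer, separated). Its dipotassium salt (KH, 18-crown-6, THF, rt) undergoes anionic oxy-Cope rearrangement through the chair in which H6 eclipses the ring methyl, which delivers the allyl group to the α face of C1; cold acidic quench gives the aldehyde F6 with the formyl group trans to isopropyl. 2-Methylallylmagnesium chloride then gives the diene diol F7. Ring-closing metathesis with the second-generation Grubbs catalyst (CH2Cl2, 40 °C) closes the seven-membered ring to the bicyclic diol F8 (C6 epimers), and Dess–Martin periodinane oxidation returns to 8.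

Step 1 (aldol ring contraction). The β-hydroxy aldehyde 3 can lose water or undergo retro-aldol cleavage before the enamine closes the ring. The fallback sets out from 1 and comes back at 4. Et3SiOTf and 2,6-lutidine give the triethylsilyl ether of terpinen-4-ol F1. Ozonolysis with Me2S work-up and then piperidinium acetate lead, through the secondary ozonide F2 and the silyloxy keto aldehyde F3, to the silyl-protected enal F4. n-Bu4NF in THF removes the silyl group and gives 4.

Step 7 (face of epoxidation). If the flexible seven-membered ring lets the oxidant reach the β face, the wrong epoxide forms. The fallback sets out from 11 and comes back at 13. N-Bromosuccinimide in aqueous THF forms the bromonium ion on the face the electrophile prefers, and water opens it anti at C8 to give the bromohydrin 9β-bromo-4β,8α-dihydroxydaucan-6β-yl 4-acetoxybenzoate F9. K2CO3 in MeOH then closes the oxirane with inversion at C9, which places the epoxide on the face opposite to direct epoxidation, and cleaves the aryl acetate in the same flask to give 13.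

**Further compounds**
F1 | step 1 | triethyl{[(1S)-4-methyl-1-(propan-2-yl)cyclohex-3-en-1-yl]oxy}silane | CC1=CC[C@](O[Si](CC)(CC)CC)(C(C)C)CC1
F2 | step 1 | secondary ozonide of F1 (bridgehead epimers) | CC12CC[C@@](O[Si](CC)(CC)CC)(C(C)C)CC(OO1)O2
F3 | step 1 | (3S)-6-oxo-3-(propan-2-yl)-3-[(triethylsilyl)oxy]heptanal | O=CC[C@](O[Si](CC)(CC)CC)(C(C)C)CCC(C)=O
F4 | step 1 | (5R)-2-methyl-5-(propan-2-yl)-5-[(triethylsilyl)oxy]cyclopent-1-ene-1-carbaldehyde | CC1=C(C=O)[C@](O[Si](CC)(CC)CC)(C(C)C)CC1
F5 | step 4 | (1S)-1-[(5R)-5-hydroxy-2-methyl-5-(propan-2-yl)cyclopent-1-en-1-yl]but-3-en-1-ol | CC1=C([C@@H](O)CC=C)[C@](O)(C(C)C)CC1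
F6 | step 4 | (1R,2R,5R)-5-hydroxy-2-methyl-2-(prop-2-en-1-yl)-5-(propan-2-yl)cyclopentane-1-carbaldehyde | CC(C)[C@]1(O)CC[C@](C)(CC=C)[C@H]1C=O
F7 | step 4 | 1-[(1S,2R,5R)-5-hydroxy-2-methyl-2-(prop-2-en-1-yl)-5-(propan-2-yl)cyclopentyl]-3-methylbut-3-en-1-ol (carbinol epimers) | CC(C)[C@]1(O)CC[C@](C)(CC=C)[C@H]1C(O)CC(C)=C
F8 | step 4 | (3R,3aS,8aR)-6,8a-dimethyl-3-(propan-2-yl)-1,2,3,3a,4,5,8,8a-octahydroazulene-3,4-diol (C4 epimers) | CC(C)[C@]1(O)CC[C@]2(C)CC=C(C)CC(O)[C@H]21
F9 | step 7 | 9β-bromo-4β,8α-dihydroxydaucan-6β-yl 4-acetoxybenzoate | CC(C)[C@]1(O)CC[C@]2(C)C[C@@H](Br)[C@](C)(O)C[C@@H](OC(=O)c3ccc(OC(C)=O)cc3)[C@H]21
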